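**Strategy.** The oxane ring (O1, C2 aryl, C3 side chain, C4 hydroxyl, C5, C6 arylethyl) is opened at C4–C5 and O1–C6. An acyclic β-hydroxy Weinreb amide that already holds C2, C3 and the complete C3 side chain acylates a C5–C6 alkenyllithium; the β′-hydroxy enone so formed closes by oxa-Michael addition in the same operation, giving both bonds and the C6 stereocentre. The step exploits the 1,3-relation of O1 and the C4 oxygen and the equatorial preference of the C2, C3 and C6 substituents; the axial C4 hydroxyl follows from hydride reduction. The precursor comes from an organocatalytic oxygenation, an organocopper conjugate addition and an auxiliary-controlled anti-aldol reaction.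

Key step: step 13

Remark: TBS = tert-butyldimethylsilyl and Ar = 4-(tert-butyldimethylsilyloxy)phenyl; side-chain carbons are primed (C3′ on the ring, C4′ the carbinol); compounds 1, 5, 7, 8, 11 and 12 are taken as commercial.

Step 1
Reactants: 1 methyl 3-(4-hydroxyphenyl)propanoate
Product: 2 methyl 3-Ar-propanoate
Conditions: TBSCl, imidazole, DMF, rt
Reagents that add atoms: tert-butyldimethylsilyl chloride, CC(C)(C)[Si](C)(C)Cl
Why: Imidazole-mediated silyl ether formation on the phenol; no stereocentre is involved.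

Step 2
Reactants: 2 methyl 3-Ar-propanoate
Product: 3 3-Ar-propanal
Conditions: i-Bu2AlH, CH2Cl2, −78 °C; aq potassium sodium tartrate
Reagents that add atoms: none
Why: Partial ester reduction with i-Bu2AlH should stop at the tetrahedral aluminate at low temperature and release the aldehyde on work-up.

Step 3
Reactants: 3 3-Ar-propanal
Product: 4 (E)-1-iodo-4-Ar-but-1-ene
Conditions: CrCl2, CHI3, THF/dioxane, 0 °C to rt
Reagents that add atoms: iodoform, IC(I)I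
Why: Takai olefination through a geminal dichromium species should give mainly the E-vinyl iodide; any Z isomer converges later because the alkene geometry is lost in step 13.

Step 4
Reactants: 5 4-(tert-butyldimethylsilyloxy)benzaldehyde
Product: 6 (E)-1-iodo-2-Ar-ethene
Conditions: CrCl2, CHI3, THF, 0 °C to rt
Reagents that add atoms: iodoform, IC(I)I
Why: Takai olefination of an aromatic aldehyde, which should be strongly E-selective.

Step 5
Reactants: 7 4-iodophenol; 8 pent-4-en-1-ol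
Product: 9 5-(4-hydroxyphenyl)pentanal
Conditions: Pd(OAc)2 (cat.), n-Bu4NCl, LiCl, LiOAc, DMF, 70 °C
Reagents that add atoms: none
Why: Heck arylation at the terminal alkene carbon followed by palladium hydride chain walking to the carbinol carbon (redox-relay Heck reaction) should deliver the saturated aldehyde.

Step 6
Reactants: 9 5-(4-hydroxyphenyl)pentanal
Product: 10 5-Ar-pentanal
Conditions: TBSCl, imidazole, CH2Cl2, 0 °C
Reagents that add atoms: tert-butyldimethylsilyl chloride, CC(C)(C)[Si](C)(C)Cl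
Why: Chemoselective phenol silylation; the aldehyde is untouched.

Step 7
Reactants: 11 (S)-4-benzyloxazolidin-2-one; 12 2-(diethoxyphosphoryl)acetic acid
Product: 13 (S)-4-benzyl-3-[2-(diethoxyphosphoryl)acetyl]oxazolidin-2-one
Conditions: t-BuCOCl, Et3N, THF, −20 °C; then 11, LiCl, rt
Reagents that add atoms: none
Why: N-Acylation of the oxazolidinone through the mixed pivalic anhydride gives the Horner–Wadsworth–Emmons reagent that carries the auxiliary.

Step 8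
Reactants: 10 5-Ar-pentanal; 13 (S)-4-benzyl-3-[2-(diethoxyphosphoryl)acetyl]oxazolidin-2-one
Product: 16 (S)-4-benzyl-3-[(2E,4S)-4-hydroxy-7-Ar-hept-2-enoyl]oxazolidin-2-one, via α-aminoxy aldehyde 14 (not isolated), via O-anilino enoyl imide 15 (not isolated)
Conditions: D-proline (cat.), PhNO, DMSO, rt; then 13, LiCl, i-Pr2NEt, MeCN, 0 °C; then Cu(OAc)2 (cat.), EtOH, rt
Reagents that add atoms: nitrosobenzene, O=Nc1ccccc1
Why: Proline-catalysed enamine α-aminoxylation (D-proline directs O-attack to give the S-configured α-oxy aldehyde), immediate E-selective Horner–Wadsworth–Emmons olefination before the labile aldehyde can racemise, and copper-catalysed N–O cleavage should set the C4′ carbinol centre.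

Step 9
Reactants: 16 (S)-4-benzyl-3-[(2E,4S)-4-hydroxy-7-Ar-hept-2-enoyl]oxazolidin-2-one
Product: 17 (S)-4-benzyl-3-[(2E,4S)-4-(TBSO)-7-Ar-hept-2-enoyl]oxazolidin-2-one
Conditions: TBSCl, imidazole, DMF, rt
Reagents that add atoms: tert-butyldimethylsilyl chloride, CC(C)(C)[Si](C)(C)Cl
Why: Silylation of the allylic alcohol installs the bulky γ-silyloxy group that steers the next step.

Step 10
Reactants: 6 (E)-1-iodo-2-Ar-ethene; 17 (S)-4-benzyl-3-[(2E,4S)-4-(TBSO)-7-Ar-hept-2-enoyl]oxazolidin-2-one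
Product: 20 (S)-4-benzyl-3-[(3S,4S)-7-Ar-3-((E)-2-Ar-vinyl)-4-(TBSO)heptanoyl]oxazolidin-2-one, via alkenyllithium 18 (not isolated), via alkenylcopper 19 (not isolated)
Conditions: 6, t-BuLi, Et2O, −78 °C; CuI·SMe2, THF; TMSI, then 17, −78 to −30 °C
Reagents that add atoms: none
Why: Conjugate addition of a monoalkenylcopper reagent activated by TMSI should occur anti to the γ-silyloxy group of the E-enoyl imide (Felkin–Anh-type control), and because no magnesium is present the imide should react through its non-chelated, dipole-opposed rotamer in which the benzyl group shields the same face, so C3′ is set.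

Step 11
Reactants: 20 (S)-4-benzyl-3-[(3S,4S)-7-Ar-3-((E)-2-Ar-vinyl)-4-(TBSO)heptanoyl]oxazolidin-2-one; 5 4-(tert-butyldimethylsilyloxy)benzaldehyde
Product: 22 (S)-4-benzyl-3-[(2R,3R,4S)-7-Ar-2-((S)-Ar(hydroxy)methyl)-3-((E)-2-Ar-vinyl)-4-(TBSO)heptanoyl]oxazolidin-2-one, via trimethylsilyl ether 21 (not isolated)
Conditions: MgCl2 (cat.), Et3N, TMSCl, EtOAc, rt; then 1 M HCl, THF, 0 °C
Reagents that add atoms: none
Why: Magnesium-dichloride-catalysed direct anti-aldol reaction of an N-acyloxazolidinone, in which the chelated Z-enolate should add to the non-enolisable aldehyde on the face away from the benzyl group through a boat-like transition state, setting ring carbons C2 and C3 anti under auxiliary control before the silyl ether is hydrolysed on work-up.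

Step 12
Reactants: 22 (S)-4-benzyl-3-[(2R,3R,4S)-7-Ar-2-((S)-Ar(hydroxy)methyl)-3-((E)-2-Ar-vinyl)-4-(TBSO)heptanoyl]oxazolidin-2-one
Product: 23 (2R,3R,4S)-7-Ar-2-((S)-Ar(hydroxy)methyl)-3-((E)-2-Ar-vinyl)-4-(TBSO)-N-methoxy-N-methylheptanamide
Conditions: MeONHMe·HCl, AlMe3, THF, 0 °C to rt
Reagents that add atoms: N,O-dimethylhydroxylamine hydrochloride, CNOC.Cl
Why: Aluminium amide transamination, assisted by the free β-hydroxyl as its aluminium alkoxide, should give the Weinreb amide and release the auxiliary without touching the stereocentres.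

Step 13
Reactants: 4 (E)-1-iodo-4-Ar-but-1-ene; 23 (2R,3R,4S)-7-Ar-2-((S)-Ar(hydroxy)methyl)-3-((E)-2-Ar-vinyl)-4-(TBSO)-N-methoxy-N-methylheptanamide
Product: 26 (2S,3R,6S)-2-Ar-3-[(1E,3R,4S)-1,7-di-Ar-4-(TBSO)hept-1-en-3-yl]-6-(2-Ar-ethyl)oxan-4-one, via alkenyllithium 24 (not isolated), via hydroxy enone 25 (not isolated)
Conditions: 4, t-BuLi, Et2O, −78 °C; then 23, THF, −78 to −40 °C; aq NH4Cl; then Amberlyst-15, CH2Cl2, 0 °C to rt
Reagents that add atoms: none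
Why: Iodine–lithium exchange gives alkenyllithium 24, which adds once to Weinreb amide 23 through the stable chelated tetrahedral adduct to form the C4–C5 bond and, after protonation, β′-hydroxy enone 25; acid then triggers conjugate addition of the C2 hydroxyl to C6, which forms the O1–C6 bond. The closest known reaction type is the Weinreb ketone synthesis followed by intramolecular oxa-Michael cyclisation of a hydroxy enone to a cis-2,6-disubstituted tetrahydropyran-4-one. The oxane ring closes in the 6-endo-trig mode. The new C6 stereocentre is controlled by the existing C2 and C3 centres through a chair transition state with the aryl group, the C3 side chain and the arylethyl group all equatorial, which is also the thermodynamic outcome of the reversible addition. The step needs single addition at the acyl carbon and cyclisation in preference to dehydration or retro-aldol cleavage of the benzylic aldol; the Weinreb chelate, excess organolithium to cover the free hydroxyl and a mild solid acid at low temperature should secure this.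

Step 14
Reactants: 26 (2S,3R,6S)-2-Ar-3-[(1E,3R,4S)-1,7-di-Ar-4-(TBSO)hept-1-en-3-yl]-6-(2-Ar-ethyl)oxan-4-one
Product: 27 (2S,3S,4S,6S)-2-Ar-3-[(1E,3R,4S)-1,7-di-Ar-4-(TBSO)hept-1-en-3-yl]-6-(2-Ar-ethyl)oxan-4-ol
Conditions: LiBH(s-Bu)3, THF, −78 °C
Reagents that add atoms: none
Why: Substrate-controlled ketone reduction in which the bulky LiBH(s-Bu)3 should attack the chair oxanone from the equatorial direction, giving the axial C4 alcohol cis to the equatorial C3 substituent.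

Step 15
Reactants: 27 (2S,3S,4S,6S)-2-Ar-3-[(1E,3R,4S)-1,7-di-Ar-4-(TBSO)hept-1-en-3-yl]-6-(2-Ar-ethyl)oxan-4-ol
Product: 28 (2S,3S,4S,6S)-2-(4-hydroxyphenyl)-3-[(1E,3R,4S)-4-hydroxy-1,7-bis(4-hydroxyphenyl)hept-1-en-3-yl]-6-[2-(4-hydroxyphenyl)ethyl]oxan-4-ol
Conditions: HF·pyridine, pyridine, THF, 0 °C to rt
Reagents that add atoms: none
Why: Fluoride-mediated cleavage of all five silyl ethers under buffered conditions should leave the p-hydroxybenzylic ring ether and the styrene untouched.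

**Compound list**

1 | methyl 3-(4-hydroxyphenyl)propanoate | COC(=O)CCc1ccc(O)cc1 | starting material
2 | methyl 3-Ar-propanoate | COC(=O)CCc1ccc(O[Si](C)(C)C(C)(C)C)cc1 | intermediate
3 | 3-Ar-propanal | O=CCCc1ccc(O[Si](C)(C)C(C)(C)C)cc1 | intermediate
4 | (E)-1-iodo-4-Ar-but-1-ene | I/C=C/CCc1ccc(O[Si](C)(C)C(C)(C)C)cc1 | intermediate
5 | 4-(tert-butyldimethylsilyloxy)benzaldehyde | O=Cc1ccc(O[Si](C)(C)C(C)(C)C)cc1 | starting material
6 | (E)-1-iodo-2-Ar-ethene | I/C=C/c1ccc(O[Si](C)(C)C(C)(C)C)cc1 | intermediate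
7 | 4-iodophenol | Oc1ccc(I)cc1 | starting material
8 | pent-4-en-1-ol | C=CCCCO | starting material
9 | 5-(4-hydroxyphenyl)pentanal | O=CCCCCc1ccc(O)cc1 | intermediate
10 | 5-Ar-pentanal | O=CCCCCc1ccc(O[Si](C)(C)C(C)(C)C)cc1 | intermediate
11 | (S)-4-benzyloxazolidin-2-one | O=C1OC[C@H](Cc2ccccc2)N1 | starting material
12 | 2-(diethoxyphosphoryl)acetic acid | CCOP(=O)(OCC)CC(=O)O | starting material
13 | (S)-4-benzyl-3-[2-(diethoxyphosphoryl)acetyl]oxazolidin-2-one | CCOP(=O)(OCC)CC(=O)N1[C@@H](Cc2ccccc2)COC1=O | intermediate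
14 | (S)-2-(N-phenylaminooxy)-5-Ar-pentanal | O=C[C@@H](ONc1ccccc1)CCCc1ccc(O[Si](C)(C)C(C)(C)C)cc1 | intermediate
15 | (S)-4-benzyl-3-[(2E,4S)-4-(N-phenylaminooxy)-7-Ar-hept-2-enoyl]oxazolidin-2-one | O=C(/C=C/[C@@H](ONc1ccccc1)CCCc1ccc(O[Si](C)(C)C(C)(C)C)cc1)N1[C@@H](Cc2ccccc2)COC1=O | intermediate
16 | (S)-4-benzyl-3-[(2E,4S)-4-hydroxy-7-Ar-hept-2-enoyl]oxazolidin-2-one | O=C(/C=C/[C@@H](O)CCCc1ccc(O[Si](C)(C)C(C)(C)C)cc1)N1[C@@H](Cc2ccccc2)COC1=O | intermediate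
17 | (S)-4-benzyl-3-[(2E,4S)-4-(TBSO)-7-Ar-hept-2-enoyl]oxazolidin-2-one | O=C(/C=C/[C@@H](O[Si](C)(C)C(C)(C)C)CCCc1ccc(O[Si](C)(C)C(C)(C)C)cc1)N1[C@@H](Cc2ccccc2)COC1=O | intermediate
18 | (E)-2-Ar-vinyllithium | [Li]/C=C/c1ccc(O[Si](C)(C)C(C)(C)C)cc1 | intermediate
19 | (E)-2-Ar-vinylcopper | [Cu]/C=C/c1ccc(O[Si](C)(C)C(C)(C)C)cc1 | intermediate
20 | (S)-4-benzyl-3-[(3S,4S)-7-Ar-3-((E)-2-Ar-vinyl)-4-(TBSO)heptanoyl]oxazolidin-2-one | CC(C)(C)[Si](C)(C)Oc1ccc(/C=C/[C@H](CC(=O)N2[C@@H](Cc3ccccc3)COC2=O)[C@@H](O[Si](C)(C)C(C)(C)C)CCCc2ccc(O[Si](C)(C)C(C)(C)C)cc2)cc1 | intermediate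
21 | trimethylsilyl ether of 22 at the benzylic hydroxyl | CC(C)(C)[Si](C)(C)Oc1ccc(/C=C/[C@H]([C@@H](C(=O)N2[C@@H](Cc3ccccc3)COC2=O)[C@@H](c2ccc(O[Si](C)(C)C(C)(C)C)cc2)O[Si](C)(C)C)[C@@H](O[Si](C)(C)C(C)(C)C)CCCc2ccc(O[Si](C)(C)C(C)(C)C)cc2)cc1 | intermediate
22 | (S)-4-benzyl-3-[(2R,3R,4S)-7-Ar-2-((S)-Ar(hydroxy)methyl)-3-((E)-2-Ar-vinyl)-4-(TBSO)heptanoyl]oxazolidin-2-one | CC(C)(C)[Si](C)(C)Oc1ccc(/C=C/[C@H]([C@@H](C(=O)N2[C@@H](Cc3ccccc3)COC2=O)[C@@H](c2ccc(O[Si](C)(C)C(C)(C)C)cc2)O)[C@@H](O[Si](C)(C)C(C)(C)C)CCCc2ccc(O[Si](C)(C)C(C)(C)C)cc2)cc1 | intermediate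
23 | (2R,3R,4S)-7-Ar-2-((S)-Ar(hydroxy)methyl)-3-((E)-2-Ar-vinyl)-4-(TBSO)-N-methoxy-N-methylheptanamide | CC(C)(C)[Si](C)(C)Oc1ccc(/C=C/[C@H]([C@@H](C(=O)N(C)OC)[C@@H](c2ccc(O[Si](C)(C)C(C)(C)C)cc2)O)[C@@H](O[Si](C)(C)C(C)(C)C)CCCc2ccc(O[Si](C)(C)C(C)(C)C)cc2)cc1 | intermediate
24 | (E)-4-Ar-but-1-en-1-yllithium | [Li]/C=C/CCc1ccc(O[Si](C)(C)C(C)(C)C)cc1 | intermediate
25 | (3E,6R,7R,8S)-1,11-di-Ar-6-((S)-Ar(hydroxy)methyl)-7-((E)-2-Ar-vinyl)-8-(TBSO)undec-3-en-5-one | CC(C)(C)[Si](C)(C)Oc1ccc(/C=C/[C@H]([C@@H](C(=O)/C=C/CCc2ccc(O[Si](C)(C)C(C)(C)C)cc2)[C@@H](c2ccc(O[Si](C)(C)C(C)(C)C)cc2)O)[C@@H](O[Si](C)(C)C(C)(C)C)CCCc2ccc(O[Si](C)(C)C(C)(C)C)cc2)cc1 | intermediate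
26 | (2S,3R,6S)-2-Ar-3-[(1E,3R,4S)-1,7-di-Ar-4-(TBSO)hept-1-en-3-yl]-6-(2-Ar-ethyl)oxan-4-one | CC(C)(C)[Si](C)(C)Oc1ccc(/C=C/[C@H]([C@@H]2[C@@H](c3ccc(O[Si](C)(C)C(C)(C)C)cc3)O[C@@H](CCc3ccc(O[Si](C)(C)C(C)(C)C)cc3)CC2=O)[C@@H](O[Si](C)(C)C(C)(C)C)CCCc2ccc(O[Si](C)(C)C(C)(C)C)cc2)cc1 | intermediate
27 | (2S,3S,4S,6S)-2-Ar-3-[(1E,3R,4S)-1,7-di-Ar-4-(TBSO)hept-1-en-3-yl]-6-(2-Ar-ethyl)oxan-4-ol | CC(C)(C)[Si](C)(C)Oc1ccc(/C=C/[C@H]([C@@H]2[C@@H](c3ccc(O[Si](C)(C)C(C)(C)C)cc3)O[C@@H](CCc3ccc(O[Si](C)(C)C(C)(C)C)cc3)C[C@@H]2O)[C@@H](O[Si](C)(C)C(C)(C)C)CCCc2ccc(O[Si](C)(C)C(C)(C)C)cc2)cc1 | intermediate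
28 | (2S,3S,4S,6S)-2-(4-hydroxyphenyl)-3-[(1E,3R,4S)-4-hydroxy-1,7-bis(4-hydroxyphenyl)hept-1-en-3-yl]-6-[2-(4-hydroxyphenyl)ethyl]oxan-4-ol | Oc1ccc(/C=C/[C@H]([C@@H]2[C@@H](c3ccc(O)cc3)O[C@@H](CCc3ccc(O)cc3)C[C@@H]2O)[C@@H](O)CCCc2ccc(O)cc2)cc1 | target

**Step count.** Total: 15 steps. Longest linear sequence: 10 steps (steps 5, 6, 8, 9, 10, 11, 12, 13, 14, 15).

**Steps most likely to fail**

1. Step 13 (key step). Addition of 24 to the congested amide may be slow and give way to enolisation, and the benzylic aldol 25 may dehydrate or undergo retro-aldol cleavage during acid treatment instead of cyclising. The fallback sets out from 23 and comes back at 27, and still forms both ring bonds in one operation. Amide 23 would be silylated (Et3SiOTf, 2,6-lutidine) to the triethylsilyl ether of 23, F1, and reduced with i-Bu2AlH to (2R,3R,4S)-7-Ar-2-[(S)-Ar(triethylsilyloxy)methyl]-3-[(E)-2-Ar-vinyl]-4-(TBSO)heptanal, F2. Commercial 4-(4-hydroxyphenyl)butan-2-one would be silylated to 4-Ar-butan-2-one, F3, and converted (LDA, TMSCl) into its kinetic enol silane, tert-butyldimethyl{4-[3-(trimethylsilyloxy)but-3-en-1-yl]phenoxy}silane, F4. A chelation-controlled Mukaiyama aldol addition of F4 to F2 (Me2AlCl, CH2Cl2, −78 °C) should form C4–C5 with the anti-Felkin, 1,3-syn sense. Acidic work-up should then remove the triethylsilyl group, so that the hydroxy ketone closes through O1–C6 to the cyclic hemiketal, the 6-hydroxy derivative of 27, F5. Reduction with Et3SiH and BF3·OEt2 by axial hydride delivery to the oxocarbenium ion should give 27.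

2. Step 10. Facial selectivity may be poor if auxiliary and γ-silyloxy centre do not act in concert, and the allylic silyloxy group may be lost by reductive elimination. The fallback sets out from 10 and comes back at 20, using a ring template instead of acyclic control. Aldehyde 10 would be taken through 14 as in step 8 but olefinated with ethyl 2-(diphenoxyphosphoryl)acetate (Z-selective Horner–Wadsworth–Emmons reagent) to ethyl (2Z,4S)-4-(N-phenylaminooxy)-7-Ar-hept-2-enoate, F6. Copper-catalysed N–O cleavage with lactonisation should give the butenolide (S)-5-(3-Ar-propyl)furan-2(5H)-one, F7. Organocopper 19 should add anti to the ring substituent to give (4S,5S)-5-(3-Ar-propyl)-4-[(E)-2-Ar-vinyl]dihydrofuran-2(3H)-one, F8. Opening with LiOH, full silylation (TBSOTf, 2,6-lutidine) and mild aqueous acid hydrolysis of the silyl ester should give (3S,4S)-7-Ar-3-[(E)-2-Ar-vinyl]-4-(TBSO)heptanoic acid, F9. Its mixed pivalic anhydride would acylate lithiated 11 to give 20.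

3. Step 11. The hindered β-branched imide may react sluggishly with the electron-rich aldehyde, and anti selectivity may erode. The fallback sets out from 20 and comes back at 26, relying on thermodynamic correction of C3. A dibutylboron aldol reaction of 20 with 5 (n-Bu2BOTf, i-Pr2NEt, CH2Cl2) should give the syn adduct with the correct carbinol centre, (S)-4-benzyl-3-[(2S,3R,4S)-7-Ar-2-((S)-Ar(hydroxy)methyl)-3-((E)-2-Ar-vinyl)-4-(TBSO)heptanoyl]oxazolidin-2-one, F10. Transamination as in step 12 would give the (2S,3R,4S)-configured Weinreb amide, F11. Reaction with 24 and cyclisation as in step 13 would give the 2,3-cis oxanone (2S,3S,6S)-2-Ar-3-[(1E,3R,4S)-1,7-di-Ar-4-(TBSO)hept-1-en-3-yl]-6-(2-Ar-ethyl)oxan-4-one, F12. Epimerisation at C3 with DBU, α to the ketone, should then lead to the all-equatorial 26.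

**Further compounds**

F1 | step 13 | triethylsilyl ether of 23 | CC(C)(C)[Si](C)(C)Oc1ccc(/C=C/[C@H]([C@@H](C(=O)N(C)OC)[C@@H](c2ccc(O[Si](C)(C)C(C)(C)C)cc2)O[Si](CC)(CC)CC)[C@@H](O[Si](C)(C)C(C)(C)C)CCCc2ccc(O[Si](C)(C)C(C)(C)C)cc2)cc1
F2 | step 13 | (2R,3R,4S)-7-Ar-2-[(S)-Ar(triethylsilyloxy)methyl]-3-[(E)-2-Ar-vinyl]-4-(TBSO)heptanal | CC(C)(C)[Si](C)(C)Oc1ccc(/C=C/[C@H]([C@@H](C=O)[C@@H](c2ccc(O[Si](C)(C)C(C)(C)C)cc2)O[Si](CC)(CC)CC)[C@@H](O[Si](C)(C)C(C)(C)C)CCCc2ccc(O[Si](C)(C)C(C)(C)C)cc2)cc1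
F3 | step 13 | 4-Ar-butan-2-one | CC(=O)CCc1ccc(O[Si](C)(C)C(C)(C)C)cc1
F4 | step 13 | tert-butyldimethyl{4-[3-(trimethylsilyloxy)but-3-en-1-yl]phenoxy}silane | C=C(O[Si](C)(C)C)CCc1ccc(O[Si](C)(C)C(C)(C)C)cc1
F5 | step 13 | cyclic hemiketal, 6-hydroxy derivative of 27 | CC(C)(C)[Si](C)(C)Oc1ccc(/C=C/[C@H]([C@@H]2[C@@H](c3ccc(O[Si](C)(C)C(C)(C)C)cc3)O[C@@](O)(CCc3ccc(O[Si](C)(C)C(C)(C)C)cc3)C[C@@H]2O)[C@@H](O[Si](C)(C)C(C)(C)C)CCCc2ccc(O[Si](C)(C)C(C)(C)C)cc2)cc1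
F6 | step 10 | ethyl (2Z,4S)-4-(N-phenylaminooxy)-7-Ar-hept-2-enoate | CCOC(=O)/C=C\[C@@H](ONc1ccccc1)CCCc1ccc(O[Si](C)(C)C(C)(C)C)cc1
F7 | step 10 | (S)-5-(3-Ar-propyl)furan-2(5H)-one | O=C1C=C[C@H](CCCc2ccc(O[Si](C)(C)C(C)(C)C)cc2)O1
F8 | step 10 | (4S,5S)-5-(3-Ar-propyl)-4-[(E)-2-Ar-vinyl]dihydrofuran-2(3H)-one | O=C1C[C@@H](/C=C/c2ccc(O[Si](C)(C)C(C)(C)C)cc2)[C@H](CCCc2ccc(O[Si](C)(C)C(C)(C)C)cc2)O1
F9 | step 10 | (3S,4S)-7-Ar-3-[(E)-2-Ar-vinyl]-4-(TBSO)heptanoic acid | OC(=O)C[C@@H](/C=C/c1ccc(O[Si](C)(C)C(C)(C)C)cc1)[C@@H](O[Si](C)(C)C(C)(C)C)CCCc1ccc(O[Si](C)(C)C(C)(C)C)cc1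
F10 | step 11 | (S)-4-benzyl-3-[(2S,3R,4S)-7-Ar-2-((S)-Ar(hydroxy)methyl)-3-((E)-2-Ar-vinyl)-4-(TBSO)heptanoyl]oxazolidin-2-one | CC(C)(C)[Si](C)(C)Oc1ccc(/C=C/[C@H]([C@H](C(=O)N2[C@@H](Cc3ccccc3)COC2=O)[C@@H](c2ccc(O[Si](C)(C)C(C)(C)C)cc2)O)[C@@H](O[Si](C)(C)C(C)(C)C)CCCc2ccc(O[Si](C)(C)C(C)(C)C)cc2)cc1
F11 | step 11 | (2S,3R,4S)-7-Ar-2-((S)-Ar(hydroxy)methyl)-3-((E)-2-Ar-vinyl)-4-(TBSO)-N-methoxy-N-methylheptanamide | CC(C)(C)[Si](C)(C)Oc1ccc(/C=C/[C@H]([C@H](C(=O)N(C)OC)[C@@H](c2ccc(O[Si](C)(C)C(C)(C)C)cc2)O)[C@@H](O[Si](C)(C)C(C)(C)C)CCCc2ccc(O[Si](C)(C)C(C)(C)C)cc2)cc1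
F12 | step 11 | (2S,3S,6S)-2-Ar-3-[(1E,3R,4S)-1,7-di-Ar-4-(TBSO)hept-1-en-3-yl]-6-(2-Ar-ethyl)oxan-4-one | CC(C)(C)[Si](C)(C)Oc1ccc(/C=C/[C@H]([C@H]2[C@@H](c3ccc(O[Si](C)(C)C(C)(C)C)cc3)O[C@@H](CCc3ccc(O[Si](C)(C)C(C)(C)C)cc3)CC2=O)[C@@H](O[Si](C)(C)C(C)(C)C)CCCc2ccc(O[Si](C)(C)C(C)(C)C)cc2)cc1
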